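A neighbour of this flask is read early; the flask here stands longer, and you want to know how much target is still there when it is read.

    target → over-reaction product (k1 = 0.177 /min)
    target ⇌ product in the second phase, rate k2*([target] - [product in the second phase]/K2) per volume of the first phase (K2 = 2.3, k2 = 0.0526 /min)
    starting material + reagent in the reaction phase → target (k3 = 7.92 /M/min)
    target → decomposed product (k4 = 0.0150 /min)
    reagent in the reaction phase ⇌ reagent in the second phase, rate k5*([reagent in the reaction phase] - [reagent in the second phase]/K5) per volume of the first phase (K5 = 1.0, k5 = 0.170 /min)

starting material 0.80 M; reagent in the second phase 0.880 M; time 10 min; volume of the second phase over the first 0.50

- target is meant together with its product in the second phase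
- in the second phase: reagent in the second phase, product in the second phase; everything else is in the first
- charges count per volume of the first phase; a concentration in a rate is the amount of a species over the volume of its own phase; every rate counts per litre of the first phase
- run time (flask): 10 min

1. amount of target and product in the second phase together at 10 min, in percent of the starting material charged
2. the change that raises the amount of target and product in the second phase together at 10 min, in percent of the starting material charged most ("none" if none brings more than 2 percentage points) (Friday's / Thursday's / Tuesday's / none)
3. amount of target and product in the second phase together at 10 min, in percent of the starting material charged, after Friday's

- Friday's: doubling the transfer coefficient of step 2, all else as stated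
- Thursday's: doubling the amount of reagent in the second phase, all else as stated
- Tuesday's: doubling the transfer coefficient of step 5, all else as stated

- In this flask, target in the first phase has three ways out: over-reaction and decomposition destroy it, and crossing saves it.
- Those constants fold into 21.5 %, the escape share (a branching ratio): the part of the target leaving the first phase that crosses instead of being destroyed.
- The share has no clock in it, so I add one. In this flask reagent leaves the second phase at 0.340 /min and target leaves the first at 0.245 /min, and these two steps in series leave 20.9 % in the first phase at 10 min.
- If I count the whole charge as turned over and give the escape share of the rest to the second phase, my figure for this flask is 37.9 %.
- Friday's lifts the share to 35.4 %, and the same reckoning gives 45.5 %.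
- Tuesday's leaves the share where it stands but quickens the reagent to 0.680 /min, and the same reckoning gives 33.0 %, lower than my figure for this flask.
- Thursday's also leaves the share where it stands, but my reckoning does not reach that flask: it would feed in 2.20 times the starting material charged, more reagent than there is starting material to take it.
- So my pick of Friday's is a judgement, not a comparison of three figures. My figures count no return from the second phase, so I take them as high.
- The forecast gives 34.5 %, and 41 % after Friday's, which is lower than my figures. Its ground is that the change “shelters more target in the second phase”.
- The simulation gives 34.9 % and names Friday's, which brings 4.9 percentage points and reaches 39.8 %, while Thursday's brings −5.9 points and Tuesday's −3.6 points.
- Now read the share back. Of the target gone from the first phase in this flask at 10.0 min, product in the second phase holds 18.0 %, less than the escape share of 21.5 %.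
- The neighbour flask, read at 2.5 min, holds 3.11 % as product in the second phase, 0.924 % as decomposed product and 10.9 % as over-reaction product, so its share reads 20.8 %.

(The numbers are invented; the run is a simulation.)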